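**Retrosynthetic overview**

1. Rings are lettered A (2,4,6-trihydroxyphenoxy end) to G (3,4,5-trihydroxyphenoxy end). C1 of each ring is the carbon bonded to the ether oxygen leading toward ring A (in ring A, its only ether carbon). The second ether oxygen sits on C4 in rings B, D, F and on C6 in rings C, E.
2. Feature used: rings F and G are oxygenated at C3, C4, C5 with hydrogen at C2 and C6, which is the ring of syringic and of gallic acid, and the ether oxygen each carries at C1 sits where those acids carry the carboxyl carbon. Each of the ethers O–F C1 and O–G C1 is therefore traced back to an aryl ester of the crowded phenol oxygen (E C6–O–CO–F C1, F C4–O–CO–G C1), and both CO units are extruded in one palladium-catalysed operation.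
3. The E–F–G depside comes from a ring E phenol (Baeyer–Villiger oxidation of a benzylated salicylaldehyde), syringaldehyde and 3,4,5-trimethoxybenzoyl chloride.
4. A–B–C–D is built by three copper-catalysed Ullmann couplings, each with the di-ortho-oxygenated phenol as nucleophile; the C C6 oxygen arises from a formyl group. The D C4–O–E C1 bond is then made by palladium coupling of the E–F–G triflate, and global O-demethylation ends the route.
5. No ring is formed: all seven benzene rings are bought. Order of ether bonds: F–G and E–F (key step), A–B, B–C, C–D, D–E.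

Key step: step 6

Remark: the target has no stereocentre; 2,4,6-trimethoxyphenol, 4-bromo-2,6-dimethoxyphenol and 5-bromo-1,2,3-trimethoxybenzene are taken as catalogue compounds, and all electron-rich phenols are handled under argon.

**Route**

Step 1
Reactants: 1 2-hydroxy-4,6-dimethoxybenzaldehyde
Product: 2 2-(benzyloxy)-4,6-dimethoxybenzaldehyde
Conditions: BnBr, K2CO3, DMF, 60 °C
Reagents that add atoms: benzyl bromide (BrCc1ccccc1)
Why: Williamson etherification of the acidic salicylaldehyde hydroxyl installs the one protecting group that can later be removed without touching methyl ethers.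

Step 2
Reactants: 2 2-(benzyloxy)-4,6-dimethoxybenzaldehyde
Product: 4 2-(benzyloxy)-4,6-dimethoxyphenol (ring E phenol, OH on E C6), via aryl formate 3 (not isolated)
Conditions: mCPBA, CH2Cl2, 0 °C to rt; then K2CO3 (cat.), MeOH, rt
Reagents that add atoms: mCPBA (OOC(=O)c1cccc(Cl)c1)
Why: Baeyer–Villiger (Dakin-type) oxidation, in which the 2,4,6-trioxygenated aryl group migrates far faster than hydride, gives formate 3, which methanolysis cleaves to the phenol.

Step 3
Reactants: 5 syringaldehyde (4-hydroxy-3,5-dimethoxybenzaldehyde); 6 3,4,5-trimethoxybenzoyl chloride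
Product: 7 4-formyl-2,6-dimethoxyphenyl 3,4,5-trimethoxybenzoate
Conditions: Et3N, DMAP (cat.), CH2Cl2, 0 °C to rt
Reagents that add atoms: none
Why: DMAP-catalysed O-acylation of the acidic para-formyl phenol by the acid chloride; carrying the ring F carboxyl as an aldehyde avoids the mixed anhydride that free syringic acid would form.

Step 4
Reactants: 7 4-formyl-2,6-dimethoxyphenyl 3,4,5-trimethoxybenzoate
Product: 8 3,5-dimethoxy-4-(3,4,5-trimethoxybenzoyloxy)benzoic acid
Conditions: NaClO2, NaH2PO4, 2-methyl-2-butene, t-BuOH–THF–H2O, rt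
Reagents that add atoms: sodium chlorite ([Na+].[O-]Cl=O)
Why: Pinnick oxidation converts the aldehyde to the acid under buffered, mildly acidic conditions that leave the aryl ester intact.

Step 5
Reactants: 8 3,5-dimethoxy-4-(3,4,5-trimethoxybenzoyloxy)benzoic acid; 4 2-(benzyloxy)-4,6-dimethoxyphenol
Product: 9 2-(benzyloxy)-4,6-dimethoxyphenyl 3,5-dimethoxy-4-(3,4,5-trimethoxybenzoyloxy)benzoate (E–F–G depside)
Conditions: 1-ethyl-3-(3-dimethylaminopropyl)carbodiimide hydrochloride, DMAP, CH2Cl2, rt
Reagents that add atoms: none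
Why: Steglich esterification passes the carbodiimide-activated acid as an acylpyridinium to the crowded phenol, and the neutral conditions should not transacylate the existing hindered aryl ester.

Step 6
Reactants: 9 E–F–G depside
Product: 11 1-(benzyloxy)-3,5-dimethoxy-2-[3,5-dimethoxy-4-(3,4,5-trimethoxyphenoxy)phenoxy]benzene (E–F–G trimer ether, benzyloxy on E C1), via mono-decarbonylated ester 10 (not isolated)
Conditions: Pd(OAc)2 (20 mol %), 3,4-bis(dicyclohexylphosphino)thiophene (40 mol %), K3PO4 (1.5 equiv), mesitylene (0.02 M), 150 °C, slow argon sweep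
Reagents that add atoms: none
Why: Proposed new method: zerovalent palladium, formed from Pd(OAc)2 and the electron-rich bisphosphine, should insert first into the acyl C–O bond of the F–O–CO–G ester (its leaving aryloxide carries the para carbonyl), the acyl ligand on divalent palladium should release CO, and reductive elimination from the aryl palladium aryloxide should join G C1 to the F C4 oxygen; the same cycle on ester 10 then joins F C1 to the E C6 oxygen. The closest known reaction type is the nickel- or palladium-catalysed decarbonylative etherification of single aryl esters, shown mainly for azine and other electron-poor carboxylates, so a twofold extrusion on an electron-rich depside is new. No ring is closed and no stereocentre is formed. The step needs insertion into the two ester C–O bonds and not into aryl–OMe or benzyl–O bonds, which the much weaker acyl–aryloxide bond and the constant removal of CO should secure. It also needs each aryloxide to stay on the palladium that carries its aryl partner, which the apolar, dilute medium is meant to secure. Both migrating carbons (F C1, G C1) have hydrogen on either side, so CO loss and C–O elimination are not crowded, while the crowded 2,6-dioxygenated aryloxides should speed the elimination.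

Step 7
Reactants: 11 E–F–G trimer ether (benzyl ether)
Product: 12 3,5-dimethoxy-2-[3,5-dimethoxy-4-(3,4,5-trimethoxyphenoxy)phenoxy]phenol (OH on E C1)
Conditions: H2 (1 atm), 10% Pd/C, EtOAc–MeOH, rt
Reagents that add atoms: none
Why: Catalytic hydrogenolysis cleaves only the benzyl ether; diaryl ethers and methyl ethers are inert.

Step 8
Reactants: 12 E–F–G phenol
Product: 13 3,5-dimethoxy-2-[3,5-dimethoxy-4-(3,4,5-trimethoxyphenoxy)phenoxy]phenyl trifluoromethanesulfonate
Conditions: Tf2O, pyridine, CH2Cl2, 0 °C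
Reagents that add atoms: triflic anhydride (O=S(=O)(OS(=O)(=O)C(F)(F)F)C(F)(F)F)
Why: O-sulfonylation of the phenol with triflic anhydride and pyridine turns E C1 into an electrophilic carbon for cross-coupling.

Step 9
Reactants: 14 4-bromo-2,6-dimethoxyphenol
Product: 15 2-(benzyloxy)-5-bromo-1,3-dimethoxybenzene
Conditions: BnBr, K2CO3, DMF, rt
Reagents that add atoms: benzyl bromide (BrCc1ccccc1)
Why: Williamson etherification gives the building block used for both ring B and ring D, with the crowded oxygen masked and an unflanked bromide at C1.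

Step 10
Reactants: 16 2,4,6-trimethoxyphenol; 15 2-(benzyloxy)-5-bromo-1,3-dimethoxybenzene
Product: 17 2-(benzyloxy)-1,3-dimethoxy-5-(2,4,6-trimethoxyphenoxy)benzene (A–B benzyl ether)
Conditions: CuI (10 mol %), picolinic acid (20 mol %), K3PO4, DMSO, 100 °C, argon
Reagents that add atoms: none
Why: Ligand-accelerated Ullmann diaryl ether coupling, in which the picolinate complex of monovalent copper arylates di-ortho-substituted phenoxides with aryl bromides that are unhindered, as B C1 is.

Step 11
Reactants: 17 A–B benzyl ether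
Product: 18 2,6-dimethoxy-4-(2,4,6-trimethoxyphenoxy)phenol (A–B phenol, OH on B C4)
Conditions: H2 (1 atm), 10% Pd/C, EtOAc–MeOH, rt
Reagents that add atoms: none
Why: Hydrogenolysis of the benzyl ether frees the crowded B C4 hydroxyl and touches nothing else.

Step 12
Reactants: 19 5-bromo-1,2,3-trimethoxybenzene
Product: 21 6-bromo-2,3,4-trimethoxybenzaldehyde, via alpha-chloro ether 20 (not isolated)
Conditions: Cl2CHOMe, TiCl4, CH2Cl2, −10 to 0 °C; then ice–water
Reagents that add atoms: dichloromethyl methyl ether (COC(Cl)Cl); water (O)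
Why: Rieche formylation can only attack the two equivalent free positions, each ortho and para to methoxy, and water hydrolyses chloro ether 20 to the aldehyde, placing formyl (future C C6 oxygen) next to bromide (C C1).

Step 13
Reactants: 18 A–B phenol; 21 6-bromo-2,3,4-trimethoxybenzaldehyde
Product: 22 6-[2,6-dimethoxy-4-(2,4,6-trimethoxyphenoxy)phenoxy]-2,3,4-trimethoxybenzaldehyde (A–B–C aldehyde)
Conditions: CuI (20 mol %), picolinic acid (40 mol %), K3PO4, DMSO, 90 °C, argon
Reagents that add atoms: none
Why: Ullmann coupling in which the ortho formyl group activates the bromide towards copper and towards addition–elimination, so that the 2,6-dimethoxyphenoxide of 18 should couple.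

Step 14
Reactants: 22 A–B–C aldehyde
Product: 24 6-[2,6-dimethoxy-4-(2,4,6-trimethoxyphenoxy)phenoxy]-2,3,4-trimethoxyphenol (A–B–C phenol, OH on C C6), via aryl formate 23 (not isolated)
Conditions: mCPBA, CH2Cl2, 0 °C to rt; then K2CO3 (cat.), MeOH, rt
Reagents that add atoms: mCPBA (OOC(=O)c1cccc(Cl)c1)
Why: Baeyer–Villiger (Dakin-type) oxidation, favoured because the migrating aryl carbon has oxygen on both ortho carbons and on the para carbon, followed by methanolysis of the formate.

Step 15
Reactants: 24 A–B–C phenol; 15 2-(benzyloxy)-5-bromo-1,3-dimethoxybenzene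
Product: 25 1,2,3-trimethoxy-4-[4-(benzyloxy)-3,5-dimethoxyphenoxy]-5-[2,6-dimethoxy-4-(2,4,6-trimethoxyphenoxy)phenoxy]benzene (A–B–C–D benzyl ether)
Conditions: CuI (20 mol %), picolinic acid (40 mol %), K3PO4, DMSO, 110 °C, argon
Reagents that add atoms: none
Why: Ullmann coupling with the same copper picolinate system; only the phenol is crowded, because the bromide carbon (D C1) lies between two CH groups.

Step 16
Reactants: 25 A–B–C–D benzyl ether
Product: 26 2,6-dimethoxy-4-{2,3,4-trimethoxy-6-[2,6-dimethoxy-4-(2,4,6-trimethoxyphenoxy)phenoxy]phenoxy}phenol (A–B–C–D phenol, OH on D C4)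
Conditions: H2 (1 atm), 10% Pd/C, EtOAc–MeOH, rt
Reagents that add atoms: none
Why: Hydrogenolysis removes the single benzyl ether and leaves all aryl ethers intact.

Step 17
Reactants: 26 A–B–C–D phenol; 13 E–F–G triflate
Product: 27 heptadeca-O-methyl ether of the target (A–G heptamer, all seventeen hydroxyls as OMe)
Conditions: Pd(OAc)2 (10 mol %), 2-di-tert-butylphosphino-3,4,5,6-tetramethyl-2',4',6'-triisopropylbiphenyl (15 mol %), K3PO4 (2 equiv), toluene, 100 °C, argon
Reagents that add atoms: none
Why: Buchwald–Hartwig-type C–O coupling by oxidative addition of the triflate to zerovalent palladium, exchange for the phenoxide and reductive elimination, which the bulky di-tert-butyl biarylphosphine and the crowded phenoxide both favour.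

Step 18
Reactants: 27 heptadeca-O-methyl heptamer
Product: 28 CNP0351377.0 (target)
Conditions: BBr3 (about 50 equiv), CH2Cl2, −78 °C to rt; degassed H2O, 0 °C; reversed-phase or Sephadex LH-20 purification under argon
Reagents that add atoms: none
Why: Lewis-acid ether cleavage, in which BBr3 binds each methoxy oxygen and bromide removes the methyl group by SN2, while the diaryl ether bonds (sp2 carbon on both sides) are not cleaved.

**Compound list**

1 | 2-hydroxy-4,6-dimethoxybenzaldehyde | COc1cc(O)c(C=O)c(OC)c1 | starting material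
2 | 2-(benzyloxy)-4,6-dimethoxybenzaldehyde | COc1cc(OCc2ccccc2)c(C=O)c(OC)c1 | intermediate
3 | 2-(benzyloxy)-4,6-dimethoxyphenyl formate | COc1cc(OCc2ccccc2)c(OC=O)c(OC)c1 | intermediate (not isolated)
4 | 2-(benzyloxy)-4,6-dimethoxyphenol | COc1cc(OCc2ccccc2)c(O)c(OC)c1 | intermediate
5 | syringaldehyde | COc1cc(C=O)cc(OC)c1O | starting material
6 | 3,4,5-trimethoxybenzoyl chloride | COc1cc(C(=O)Cl)cc(OC)c1OC | starting material
7 | 4-formyl-2,6-dimethoxyphenyl 3,4,5-trimethoxybenzoate | COc1cc(C=O)cc(OC)c1OC(=O)c1cc(OC)c(OC)c(OC)c1 | intermediate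
8 | 3,5-dimethoxy-4-(3,4,5-trimethoxybenzoyloxy)benzoic acid | COc1cc(C(=O)O)cc(OC)c1OC(=O)c1cc(OC)c(OC)c(OC)c1 | intermediate
9 | 2-(benzyloxy)-4,6-dimethoxyphenyl 3,5-dimethoxy-4-(3,4,5-trimethoxybenzoyloxy)benzoate (E–F–G depside) | COc1cc(OC)c(OC(=O)c2cc(OC)c(OC(=O)c3cc(OC)c(OC)c(OC)c3)c(OC)c2)c(OCc2ccccc2)c1 | intermediate
10 | 2-(benzyloxy)-4,6-dimethoxyphenyl 3,5-dimethoxy-4-(3,4,5-trimethoxyphenoxy)benzoate | COc1cc(OC)c(OC(=O)c2cc(OC)c(Oc3cc(OC)c(OC)c(OC)c3)c(OC)c2)c(OCc2ccccc2)c1 | intermediate (not isolated)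
11 | 1-(benzyloxy)-3,5-dimethoxy-2-[3,5-dimethoxy-4-(3,4,5-trimethoxyphenoxy)phenoxy]benzene (E–F–G trimer ether) | COc1cc(OC)c(Oc2cc(OC)c(Oc3cc(OC)c(OC)c(OC)c3)c(OC)c2)c(OCc2ccccc2)c1 | intermediate
12 | 3,5-dimethoxy-2-[3,5-dimethoxy-4-(3,4,5-trimethoxyphenoxy)phenoxy]phenol | COc1cc(OC)c(Oc2cc(OC)c(Oc3cc(OC)c(OC)c(OC)c3)c(OC)c2)c(O)c1 | intermediate
13 | 3,5-dimethoxy-2-[3,5-dimethoxy-4-(3,4,5-trimethoxyphenoxy)phenoxy]phenyl trifluoromethanesulfonate | COc1cc(OC)c(Oc2cc(OC)c(Oc3cc(OC)c(OC)c(OC)c3)c(OC)c2)c(OS(=O)(=O)C(F)(F)F)c1 | intermediate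
14 | 4-bromo-2,6-dimethoxyphenol | COc1cc(Br)cc(OC)c1O | starting material
15 | 2-(benzyloxy)-5-bromo-1,3-dimethoxybenzene | COc1cc(Br)cc(OC)c1OCc1ccccc1 | intermediate
16 | 2,4,6-trimethoxyphenol | COc1cc(OC)c(O)c(OC)c1 | starting material
17 | 2-(benzyloxy)-1,3-dimethoxy-5-(2,4,6-trimethoxyphenoxy)benzene | COc1cc(OC)c(Oc2cc(OC)c(OCc3ccccc3)c(OC)c2)c(OC)c1 | intermediate
18 | 2,6-dimethoxy-4-(2,4,6-trimethoxyphenoxy)phenol | COc1cc(OC)c(Oc2cc(OC)c(O)c(OC)c2)c(OC)c1 | intermediate
19 | 5-bromo-1,2,3-trimethoxybenzene | COc1cc(Br)cc(OC)c1OC | starting material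
20 | 1-bromo-2-[chloro(methoxy)methyl]-3,4,5-trimethoxybenzene | COC(Cl)c1c(Br)cc(OC)c(OC)c1OC | intermediate (not isolated)
21 | 6-bromo-2,3,4-trimethoxybenzaldehyde | COc1cc(Br)c(C=O)c(OC)c1OC | intermediate
22 | 6-[2,6-dimethoxy-4-(2,4,6-trimethoxyphenoxy)phenoxy]-2,3,4-trimethoxybenzaldehyde | COc1cc(OC)c(Oc2cc(OC)c(Oc3cc(OC)c(OC)c(OC)c3C=O)c(OC)c2)c(OC)c1 | intermediate
23 | 6-[2,6-dimethoxy-4-(2,4,6-trimethoxyphenoxy)phenoxy]-2,3,4-trimethoxyphenyl formate | COc1cc(OC)c(Oc2cc(OC)c(Oc3cc(OC)c(OC)c(OC)c3OC=O)c(OC)c2)c(OC)c1 | intermediate (not isolated)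
24 | 6-[2,6-dimethoxy-4-(2,4,6-trimethoxyphenoxy)phenoxy]-2,3,4-trimethoxyphenol | COc1cc(OC)c(Oc2cc(OC)c(Oc3cc(OC)c(OC)c(OC)c3O)c(OC)c2)c(OC)c1 | intermediate
25 | 1,2,3-trimethoxy-4-[4-(benzyloxy)-3,5-dimethoxyphenoxy]-5-[2,6-dimethoxy-4-(2,4,6-trimethoxyphenoxy)phenoxy]benzene | COc1cc(OC)c(Oc2cc(OC)c(Oc3cc(OC)c(OC)c(OC)c3Oc3cc(OC)c(OCc4ccccc4)c(OC)c3)c(OC)c2)c(OC)c1 | intermediate
26 | 2,6-dimethoxy-4-{2,3,4-trimethoxy-6-[2,6-dimethoxy-4-(2,4,6-trimethoxyphenoxy)phenoxy]phenoxy}phenol | COc1cc(OC)c(Oc2cc(OC)c(Oc3cc(OC)c(OC)c(OC)c3Oc3cc(OC)c(O)c(OC)c3)c(OC)c2)c(OC)c1 | intermediate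
27 | heptadeca-O-methyl ether of the target | COc1cc(OC)c(Oc2cc(OC)c(Oc3cc(OC)c(OC)c(OC)c3Oc3cc(OC)c(Oc4cc(OC)cc(OC)c4Oc4cc(OC)c(Oc5cc(OC)c(OC)c(OC)c5)c(OC)c4)c(OC)c3)c(OC)c2)c(OC)c1 | intermediate
28 | CNP0351377.0 | Oc1cc(O)c(Oc2cc(O)c(Oc3cc(O)c(O)c(O)c3Oc3cc(O)c(Oc4cc(O)cc(O)c4Oc4cc(O)c(Oc5cc(O)c(O)c(O)c5)c(O)c4)c(O)c3)c(O)c2)c(O)c1 | target

**Summary**

Total step count: 18. Longest linear sequence: 9 steps (steps 9, 10, 11, 13, 14, 15, 16, 17, 18, from compound 14).

**Steps most likely to fail**

1. Step 6 (Proposed new method). Oxidative addition may stall on the electron-rich esters, so that extrusion stops at ester 10. After CO loss the aryloxide may also exchange between palladium centres, or the acyl group may shift around ring F, giving scrambled ethers or reduced arenes. The fallback uses known chemistry, sets out from 14 and 4 and returns to the route at 11. Chan–Lam coupling of 14 with 3,4,5-trimethoxyphenylboronic acid (Cu(OAc)2, pyridine, 4 Å sieves, CH2Cl2, air, rt), which leaves the aryl bromide untouched, should give 5-bromo-1,3-dimethoxy-2-(3,4,5-trimethoxyphenoxy)benzene F1. Ullmann coupling of this bromide with phenol 4 (CuI, picolinic acid, K3PO4, DMSO, 100 °C) should then give 11.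

2. Step 17. The phenoxide of 26 may attack sulfur of the triflate (triflyl transfer, returning phenol 12), and exchange of the crowded phenoxide at palladium may be too slow to compete with reduction of the triflate. The fallback sets out from 13 and returns at 27. Ruthenium-catalysed triflate–iodide exchange ([(C5Me5)Ru(NCMe)3]OTf, NaI, 1,3-dimethyl-2-imidazolidinone, 100 °C) should give 1-iodo-3,5-dimethoxy-2-[3,5-dimethoxy-4-(3,4,5-trimethoxyphenoxy)phenoxy]benzene F2. This iodide is then coupled with phenol 26 under the Ullmann conditions of step 15 (CuI, picolinic acid, K3PO4, DMSO, 100 °C), which are suited to a crowded phenol with an ortho-substituted aryl iodide.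

3. Step 18. Cleavage of seventeen methyl ethers may stop short as boron aryloxides precipitate, and the free pyrogallol-type rings may oxidise in air during isolation. The fallback sets out from 27 and returns at 28. After the BBr3 treatment and quench, the crude polyphenol is acetylated without purification (Ac2O, pyridine, DMAP, rt) to the heptadecaacetate of the target F3, which is stable to air and can be purified on silica; under-demethylated acetates are separated and sent back through BBr3. Deacetylation with degassed methanolic HCl (acetyl chloride in MeOH, rt) should then release 28.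

**Further compounds**

F1 | step 6 | 5-bromo-1,3-dimethoxy-2-(3,4,5-trimethoxyphenoxy)benzene | COc1cc(Br)cc(OC)c1Oc1cc(OC)c(OC)c(OC)c1
F2 | step 17 | 1-iodo-3,5-dimethoxy-2-[3,5-dimethoxy-4-(3,4,5-trimethoxyphenoxy)phenoxy]benzene | COc1cc(OC)c(Oc2cc(OC)c(Oc3cc(OC)c(OC)c(OC)c3)c(OC)c2)c(I)c1
F3 | step 18 | heptadecaacetate of the target | CC(=O)Oc1cc(OC(C)=O)c(Oc2cc(OC(C)=O)c(Oc3cc(OC(C)=O)c(OC(C)=O)c(OC(C)=O)c3Oc3cc(OC(C)=O)c(Oc4cc(OC(C)=O)cc(OC(C)=O)c4Oc4cc(OC(C)=O)c(Oc5cc(OC(C)=O)c(OC(C)=O)c(OC(C)=O)c5)c(OC(C)=O)c4)c(OC(C)=O)c3)c(OC(C)=O)c2)c(OC(C)=O)c1
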